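**Plan**

1. The target is a central butanoylphloroglucinol ring joined through two CH2 groups to two identical 6-butanoyl-3,5-dihydroxy-4,4-dimethylcyclohexa-2,5-dien-1-one (butanoylfilicinic acid) rings. It has no stereocentre.
2. Enabling feature: each filicinic ring is a cyclic 2-acyl-1,3,5-trione. The bond from its ring carbonyl C-1 (next to the CH2-bearing C-2) to the butanoyl-bearing C-6 is the C-6→C-1 Claisen bond of a 4,4-dimethyl-3,5,7-trioxodecanoyl chain. The quaternary C(CH3)2 (C-4) blocks aromatisation, and the ortho-hydroxyls of the central ring can hold C-1 as six-membered aryl lactones (active esters).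
3. Retrosynthesis: cut the C-1–C-6 bond of both filicinic rings (twofold biomimetic Claisen closure, lactones as tethers). Then cut both C-2–C-3 bonds (malonic half ester plus a masked triketide enol lactone). Then remove the lactone rings, the two formyl carbons and the butanoyl group of the central ring.
4. Forward: the enol lactone 3,3-dimethyl-6-propylpyran-2,4-dione is made from pentan-2-one and dimethylmalonyl dichloride. Phloroglucinol is diformylated, butanoylated, annulated with Meldrum's acid to a bis-coumarin diacid and hydrogenated. Both arms are chain-extended by decarboxylative acylation, and both carbocycles are closed last while the temporary lactone rings open.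
5. Stereochemistry: none in the target. The C-3 stereocentres of the lactone intermediates form without control and vanish when these carbons become sp2 in the last step.

Key step: step 8

Assumption: in step 5 each lactone is taken to close onto the hydroxyl that is not hydrogen-bonded to the butanoyl carbonyl, giving the angular bis-lactone; a linear isomer would carry the same arms and converge on the same target in step 8.

**Route**

Step 1
Reactants: 1 pentan-2-one
Product: 2 2-(trimethylsilyloxy)pent-1-ene
Conditions: LDA (1.05 equiv), THF, −78 °C; TMSCl, −78 °C → rt; distil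
Reagents that add atoms: chlorotrimethylsilane, C[Si](C)(C)Cl
Why: Kinetic deprotonation of the methyl ketone at the CH3 group and O-silylation of the lithium enolate (kinetic silyl enol ether formation) should give the terminal enol ether; no stereocentre is formed.

Step 2
Reactants: 2 2-(trimethylsilyloxy)pent-1-ene (1.5 equiv, added slowly); 3 dimethylmalonyl dichloride (2,2-dimethylpropanedioyl dichloride)
Product: 5 3,3-dimethyl-6-propyl-2H-pyran-2,4(3H)-dione, via 2,2-dimethyl-3,5-dioxooctanoyl chloride 4 (not isolated)
Conditions: ZnCl2 (0.2 equiv), CH2Cl2/Et2O, −20 °C → rt; evaporate, distil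
Reagents that add atoms: none
Why: Lewis-acid-promoted C-acylation of a silyl enol ether by an acid chloride (Mukaiyama-type acylation) should give the β-diketone 4, whose enol oxygen then acylates the second acid chloride (6-exo-trig enol lactonisation), the reaction type by which malonyl chlorides and silyl enol ethers give pyranones.

Step 3
Reactants: 6 phloroglucinol (benzene-1,3,5-triol)
Product: 7 2,4,6-trihydroxybenzene-1,3-dicarbaldehyde
Conditions: POCl3 (2.2 equiv), DMF, 1,4-dioxane, 0 °C → rt; then ice-water
Reagents that add atoms: N,N-dimethylformamide, CN(C)C=O; water, O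
Why: Vilsmeier–Haack formylation of the electron-rich triol should stop at the dialdehyde because each formyl group deactivates the ring, and hydrolysis of the bis-iminium salt gives 7.

Step 4
Reactants: 7 2,4,6-trihydroxybenzene-1,3-dicarbaldehyde; 8 butanoyl chloride
Product: 9 5-butanoyl-2,4,6-trihydroxybenzene-1,3-dicarbaldehyde
Conditions: AlCl3 (4 equiv), PhNO2/CH2Cl2, rt → 50 °C; ice/1 M HCl
Reagents that add atoms: none
Why: Friedel–Crafts acylation should occur at the single free ring position, which is still activated by three ortho/para hydroxyl groups, as is usual for the preparation of diformyl acylphloroglucinols.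

Step 5
Reactants: 9 5-butanoyl-2,4,6-trihydroxybenzene-1,3-dicarbaldehyde; 10 Meldrum's acid (2,2-dimethyl-1,3-dioxane-4,6-dione, 2.2 equiv)
Product: 11 6-butanoyl-5-hydroxy-2,8-dioxo-2H,8H-pyrano[2,3-f]chromene-3,9-dicarboxylic acid (angular bis-coumarin diacid)
Conditions: piperidinium acetate (10 mol%), EtOH, 70 °C
Reagents that add atoms: none
Why: Knoevenagel condensation of each salicylaldehyde unit with Meldrum's acid, followed by attack of an ortho-hydroxyl on a Meldrum's carbonyl with loss of acetone, is the classical coumarin-3-carboxylic acid synthesis.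

Step 6
Reactants: 11 angular bis-coumarin diacid
Product: 12 6-butanoyl-5-hydroxy-2,8-dioxo-3,4,9,10-tetrahydro-2H,8H-pyrano[2,3-f]chromene-3,9-dicarboxylic acid (mixture of diastereomers)
Conditions: H2 (1 atm), 10% Pd/C, THF/EtOAc, rt
Reagents that add atoms: none
Why: Catalytic hydrogenation of the electron-poor C-3=C-4 bonds of coumarin-3-carboxylic acids should leave the chelated aryl ketone and the lactones untouched at 1 atm; the two new C-3 stereocentres form without control and are erased in step 8.

Step 7
Reactants: 12 bis(2-oxochroman-3-carboxylic acid) (mixture of diastereomers); 5 3,3-dimethyl-6-propyl-2H-pyran-2,4(3H)-dione (2.4 equiv)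
Product: 13 6-butanoyl-3,9-bis(2,2-dimethyl-3,5-dioxooctanoyl)-5-hydroxy-3,4,9,10-tetrahydro-2H,8H-pyrano[2,3-f]chromene-2,8-dione (mixture of diastereomers and enol tautomers)
Conditions: MgCl2 (4 equiv), Et3N (7 equiv), imidazole (0.4 equiv), MeCN/THF, 0 °C → rt; then cold 1 M HCl (−CO2)
Reagents that add atoms: none
Why: Proposed new method: the magnesium enolate of each malonic half aryl ester, chelated between carboxylate and lactone carbonyl, should attack the lactone carbonyl C-2 of enol lactone 5 (or the acyl imidazolide that imidazole forms from 5 in equilibrium), expel the magnesium 1,3-diketonate as leaving group and lose CO2 on acidification to give the 3-acyl lactone, the chelate keeping the lactone carbonyl masked as an enolate so that ring closure waits for step 8; the closest known reactions are the magnesium-mediated decarboxylative Claisen condensation of malonic half esters with acyl imidazolides and the acylation of enolates by enol lactones (first stage of the Fujimoto–Belleau reaction).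

Step 8
Reactants: 13 bis(3-acyl-chroman-2-one) carrying two tetraketide arms
Product: 15 2,2'-[(5-butanoyl-2,4,6-trihydroxy-1,3-phenylene)bis(methylene)]bis(6-butanoyl-3,5-dihydroxy-4,4-dimethylcyclohexa-2,5-dien-1-one) (target), via mono-closed chromanone 14 (not isolated)
Conditions: Et3N (8 equiv), DMAP (0.2 equiv), MeCN, 0 °C → rt; then 1 M HCl
Reagents that add atoms: none
Why: The amine converts each 1,3-diketone into its enolate, whose central carbon C-6 adds to the lactone carbonyl C-1 of the same arm; collapse of the tetrahedral intermediate expels the acidic acylphloroglucinol phenoxide, so the lactone opens as the carbocycle closes and the product is trapped as the strongly acidic enolised triketone. The closest known reaction type is the Dieckmann/Claisen cyclisation of 3,5,7-triketo esters to acylphloroglucinols (the C-6→C-1 mode of the polyketide pathway), with the aryloxide departure of a Baker–Venkataraman acyl transfer. Each carbocycle closes by 6-(enolexo)-exo-trig attack; the first closure gives 14 and the second repeats the event on the other arm. No stereocentre is created, and the two C-3 lactone stereocentres become the sp2 C-2 atoms of the filicinic rings. The step needs C- over O-acylation and Claisen over aldol closure: O-acylation through the C-5 enolate oxygen would give only a six-membered enol lactone that DMAP returns to the C-acyl product (enol ester to triketone rearrangement), and the aldol closure C-2→C-7 is reversible and cannot aromatise because C-4 is quaternary. A non-nucleophilic base at room temperature is chosen to avoid retro-Claisen cleavage at the non-enolisable C(=O)–C(CH3)2–C(=O) unit and retro-Michael scrambling of the methylene bridges.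

**Compound list**

1 | pentan-2-one | CCCC(C)=O | starting material
2 | 2-(trimethylsilyloxy)pent-1-ene | CCCC(=C)O[Si](C)(C)C | intermediate
3 | dimethylmalonyl dichloride (2,2-dimethylpropanedioyl dichloride) | CC(C)(C(=O)Cl)C(=O)Cl | starting material
4 | 2,2-dimethyl-3,5-dioxooctanoyl chloride (formed in the flask, not isolated) | CCCC(=O)CC(=O)C(C)(C)C(=O)Cl | intermediate
5 | 3,3-dimethyl-6-propyl-2H-pyran-2,4(3H)-dione | CCCC1=CC(=O)C(C)(C)C(=O)O1 | intermediate
6 | phloroglucinol (benzene-1,3,5-triol) | Oc1cc(O)cc(O)c1 | starting material
7 | 2,4,6-trihydroxybenzene-1,3-dicarbaldehyde | O=Cc1c(O)cc(O)c(C=O)c1O | intermediate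
8 | butanoyl chloride | CCCC(=O)Cl | starting material
9 | 5-butanoyl-2,4,6-trihydroxybenzene-1,3-dicarbaldehyde | CCCC(=O)c1c(O)c(C=O)c(O)c(C=O)c1O | intermediate
10 | Meldrum's acid (2,2-dimethyl-1,3-dioxane-4,6-dione) | CC1(C)OC(=O)CC(=O)O1 | starting material
11 | 6-butanoyl-5-hydroxy-2,8-dioxo-2H,8H-pyrano[2,3-f]chromene-3,9-dicarboxylic acid | CCCC(=O)c1c(O)c2C=C(C(=O)O)C(=O)Oc2c3C=C(C(=O)O)C(=O)Oc13 | intermediate
12 | 6-butanoyl-5-hydroxy-2,8-dioxo-3,4,9,10-tetrahydro-2H,8H-pyrano[2,3-f]chromene-3,9-dicarboxylic acid (mixture of diastereomers) | CCCC(=O)c1c(O)c2CC(C(=O)O)C(=O)Oc2c3CC(C(=O)O)C(=O)Oc13 | intermediate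
13 | 6-butanoyl-3,9-bis(2,2-dimethyl-3,5-dioxooctanoyl)-5-hydroxy-3,4,9,10-tetrahydro-2H,8H-pyrano[2,3-f]chromene-2,8-dione (mixture of diastereomers) | CCCC(=O)c1c(O)c2CC(C(=O)C(C)(C)C(=O)CC(=O)CCC)C(=O)Oc2c3CC(C(=O)C(C)(C)C(=O)CC(=O)CCC)C(=O)Oc13 | intermediate
14 | 8-butanoyl-6-[(5-butanoyl-2,4-dihydroxy-3,3-dimethyl-6-oxocyclohexa-1,4-dien-1-yl)methyl]-3-(2,2-dimethyl-3,5-dioxooctanoyl)-5,7-dihydroxychroman-2-one (racemic, formed in the flask, not isolated) | CCCC(=O)c1c(O)c(CC2=C(O)C(C)(C)C(O)=C(C(=O)CCC)C2=O)c(O)c3CC(C(=O)C(C)(C)C(=O)CC(=O)CCC)C(=O)Oc13 | intermediate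
15 | 2,2'-[(5-butanoyl-2,4,6-trihydroxy-1,3-phenylene)bis(methylene)]bis(6-butanoyl-3,5-dihydroxy-4,4-dimethylcyclohexa-2,5-dien-1-one) (CNP0287270.0) | CCCC(=O)C1=C(O)C(C)(C)C(O)=C(Cc2c(O)c(CC3=C(O)C(C)(C)C(O)=C(C(=O)CCC)C3=O)c(O)c(C(=O)CCC)c2O)C1=O | target

**Summary**

Total step count: 8. Longest linear sequence: 6 steps (phloroglucinol 6 to target 15, steps 3 to 8).

Steps most likely to fail:

1. Step 7 (proposed new method). The magnesium enolate may fail to attack the hindered, neopentyl-type lactone carbonyl of 5. It may instead add to the enol-ether carbon of 5 and open the ring in the wrong sense, or the half ester may simply decarboxylate without being acylated. The fallback sets out from 12 and returns to the route at 13, using a lithium polyanion in place of the magnesium malonate. Heating 12 in pyridine at about 100 °C should cause twofold decarboxylation to 6-butanoyl-5-hydroxy-3,4,9,10-tetrahydro-2H,8H-pyrano[2,3-f]chromene-2,8-dione F1. Treating F1 with LiHMDS (about 6 equiv) in THF at −78 °C should form the phenoxide and the butanoyl enolate first and the two lactone enolates last. The lactone enolates, being the most basic, should then be acylated by 5 (2.2 equiv) at the lactone carbonyl, which is a Claisen-type acylation of ester enolates by an enol lactone. An acidic quench should give 13.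

2. Step 8 (key step). Closure may stop at the O-acylated enol lactone. Adventitious nucleophiles may cleave the non-enolisable 1,3-diketone by a retro-Claisen reaction, or the base may cause retro-Michael scrambling of the methylene bridges once the filicinic rings exist. The fallback sets out from 5 (with 6 and 8) and returns at 15; it makes the same C-6→C-1 Claisen bond on a free fragment and builds the bridges afterwards. The lithium enolate of tert-butyl acetate (LDA, THF, −78 °C, 2.2 equiv) should open 5 at the lactone carbonyl to give tert-butyl 4,4-dimethyl-3,5,7-trioxodecanoate F2. KOtBu in THF (0 °C → rt) should cyclise F2 by Claisen condensation to 2-butanoyl-3,5-dihydroxy-4,4-dimethylcyclohexa-2,5-dien-1-one (butanoylfilicinic acid) F3. Friedel–Crafts acylation of 6 with 8 (AlCl3, PhNO2) should give 1-(2,4,6-trihydroxyphenyl)butan-1-one F4. The classical formaldehyde condensation of F4 with two equivalents of F3 (aqueous CH2O, dilute aqueous KOH, 0 °C, then acid) should give 15.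

3. Step 2. The silyl enol ether may be acylated on oxygen instead of carbon, two molecules of 2 may acylate both ends of 3, or HCl may desilylate 2 before it reacts. The fallback sets out from 8 and returns at 5, building the chain from the ester end. tert-Butyl 3-oxobutanoate (commercial) is dimethylated (MeI, K2CO3, acetone) to tert-butyl 2,2-dimethyl-3-oxobutanoate F5. Its only enolate (LiHMDS, 2.1 equiv, toluene/THF, −78 → 0 °C) should be C-acylated by 8 to give tert-butyl 2,2-dimethyl-3,5-dioxooctanoate F6. TFA/TFAA at rt should cleave the tert-butyl ester and close the enol lactone to 5, the standard cyclisation of tert-butyl 3,5-dioxoalkanoates to pyranones.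

**Further compounds**

F1 | step 7 | 6-butanoyl-5-hydroxy-3,4,9,10-tetrahydro-2H,8H-pyrano[2,3-f]chromene-2,8-dione | CCCC(=O)c1c(O)c2CCC(=O)Oc2c3CCC(=O)Oc13
F2 | step 8 | tert-butyl 4,4-dimethyl-3,5,7-trioxodecanoate | CCCC(=O)CC(=O)C(C)(C)C(=O)CC(=O)OC(C)(C)C
F3 | step 8 | 2-butanoyl-3,5-dihydroxy-4,4-dimethylcyclohexa-2,5-dien-1-one (butanoylfilicinic acid) | CCCC(=O)C1=C(O)C(C)(C)C(O)=CC1=O
F4 | step 8 | 1-(2,4,6-trihydroxyphenyl)butan-1-one | CCCC(=O)c1c(O)cc(O)cc1O
F5 | step 2 | tert-butyl 2,2-dimethyl-3-oxobutanoate | CC(=O)C(C)(C)C(=O)OC(C)(C)C
F6 | step 2 | tert-butyl 2,2-dimethyl-3,5-dioxooctanoate | CCCC(=O)CC(=O)C(C)(C)C(=O)OC(C)(C)C
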